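**Remark on the chemistry (one assumption):** RuCl[(R,R)-TsDPEN](p-cymene) is taken to reduce the aroyl ketone of 6 with the facial sense it shows for simple aryl alkyl ketones, which gives the (R)-carbinol; should the sense be the opposite, the (S,S)-catalyst takes its place and nothing else changes.

## Structural features

The target is a 2,3,4-trisubstituted oxolane (tetrahydrofuran), numbered here O1, C2, C3, C4, C5, with C5 an unsubstituted methylene. C2 carries a guaiacyl ring (4-hydroxy-3-methoxyphenyl), C3 a hydroxymethyl group, and C4 an exocyclic secondary carbinol carbon whose other substituent is a catechol ring (3,4-dihydroxyphenyl). Four stereocentres stand in an unbroken row, C2 (S), C3 (R), C4 (S) and the carbinol carbon (R); the ring substituents are 2,3-trans and 3,4-trans, so the two large groups on C2 and C4 are cis. The fragile parts are the catechol, which oxidises to an o-quinone in air and base, and the two benzylic C–O bonds para to an oxygen substituent (O1–C2 and the carbinol C–OH), which ionise in acid, epimerise through quinone-methide-like cations and can be hydrogenolysed. The real difficulty is not the ring but the row of four contiguous centres, one of them outside the ring, together with the need to tell three aliphatic and three phenolic hydroxyls apart. The key step exploits the fact that C2 is benzylic and para to the free hydroxyl of the guaiacyl ring: two-electron oxidation of that phenol makes C2 the exocyclic, electrophilic carbon of a p-quinone methide, which the hydroxyl on C5 can attack to form O1–C2 and the oxolane ring in one operation. Once that bond is cut, the other three centres lie on an open chain that maps onto a trans,trans-trisubstituted γ-butyrolactone, a ring on which relative configuration is easy to control.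

## Logic of the disconnections

**22 ⇒ 21 ⇒ 20.** No skeletal bond is cut; the two catechol O–H bonds become O–benzyl and the carbinol O–H becomes O–silyl. These masks are what the ring-forming step behind 20 needs: one oxidisable phenol only, and one hydroxyl only that can reach C2 through a five-membered ring. The forward steps must be mild towards the two benzylic C–O bonds: buffered fluoride for the silyl ether, and a hydrogenolysis that stops after the aryl benzyl ethers.

**20 ⇒ 18 (through 19).** The O1–C2 bond is cut, which opens the oxolane and removes the C2 stereocentre. The cut belongs here because C2 is para-hydroxybenzylic and becomes electrophilic on oxidation of the phenol. The gain is that 18 is an open-chain 1,4-diol with three stereocentres and a plain benzylic CH2 where C2 will be, needing neither oxygen nor configuration there. The forward step must oxidise the guaiacol only, deliver the C5 hydroxyl and no other nucleophile to C2, and set C2 trans to C3.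

**18 ⇒ 17 ⇒ 16 ⇒ 15.** No skeletal bond is cut; this relay places the silyl group on the secondary oxygen alone. One acyl group covers the phenol and both primary hydroxyls, so a single reagent puts them on and a single reagent takes them off. The demands are steric selectivity in the acylation (primary and phenolic over hindered secondary benzylic) and a de-acylation that is not basic, so that the silyl group cannot migrate to the neighbouring primary oxygen.

**15 ⇒ 14.** Two carbons are raised in oxidation level and one C–O bond is re-formed: the C3 hydroxymethyl carbon becomes a lactone carbonyl joined to the carbinol oxygen, the C5 carbon becomes a methyl ester, and the guaiacol carries its pivalate. The gain is a rigid five-membered lactone on which the three centres are all-trans. The forward step needs a hydride that takes three carbonyl groups to the alcohol level without touching a stereocentre.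

**14 ⇒ 8 + 12.** The bond between C3 and the benzylic carbon (C2–C3 of the target) is cut. A lactone enolate is alkylated anti to its neighbouring substituent, so the cut removes one stereocentre and the whole guaiacyl unit. The forward step must enolise the lactone α-CH2 and not the C–H next to the ester, and the electrophile must carry a phenol mask that survives an enolate.

**12 ⇒ 11 ⇒ 10 ⇒ 9.** Functional-group changes only (C–Br to C–OH to C=O; O-acyl to O–H). The ester on the phenol makes the benzylic bromide less prone to ionise and is removed later without a step of its own.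

**8 ⇒ 6 (through 7).** The lactone acyl–oxygen bond and the carbinol C–H bond are cut. The ketone is a prochiral handle next to a configurationally labile carbon, so two stereocentres come from a racemic precursor in one catalytic step. The forward step needs racemisation of the α-carbon faster than reduction, high facial control at the ketone and preference for the syn hydroxy diester, which is the one that closes to the trans lactone.

**6 ⇒ 4 + 5.** The C3–C4 bond of the target is cut: alkylation of a β-keto ester with an α-halo ester. The only demand is mono-alkylation.

**4 ⇒ 2 + 3.** The C4–C5 bond of the target is cut: the future C5 arrives as the ester carbon in a Claisen condensation of a methyl ketone with a carbonate.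

**2 ⇒ 1.** Two O–benzyl bonds are cut; the catechol is masked from the first step with a group inert to base, hydride, silver oxide and fluoride.

## Other disconnections considered

**Alternative 1:** The cut is the C4–C5 bond together with the C–O bond of the carbinol.
- Forward key step: the redox-active ester A1 (an N-acyloxyphthalimide of an O-carboxymethyl ether, with C2 and C3 in place and an (E)-styrene on C3) would be reduced by photoexcited fac-Ir(ppy)3 and lose CO2. The alkoxymethyl radical would close 5-exo-trig onto the styrene; the benzylic radical would be oxidised by the oxidised photocatalyst (tetravalent iridium) and the cation trapped by water to give A2.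
- In favour: a C–C bond, the ring, the C4 centre and the carbinol oxygen arrive in one step. The chair-like transition state of 5-hexenyl-type radicals is expected to place the new C4 substituent trans to the C3 group and cis to the C2 aryl group, which is the target pattern. No phenol is oxidised. Every oxygen carries benzyl, so the end game would be one hydrogenolysis, a step shorter than the one chosen here; on that point the alternative is the better plan.
- Against: the carbinol centre comes from water adding to a planar benzylic cation with no facial control, so A2 would be an epimer mixture. The fourth stereocentre would need an oxidation–reduction repair next to the epimerisable C4, or a separation. The C2/C3 pair of A1 needs an enantioselective synthesis of its own, and O-alkylation of a hindered, ionisable benzylic alcohol with a haloacetate is not trivial.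
- Comparison: on structure, the chosen plan fixes the carbinol centre first and uses it and the lactone ring to set the others, whereas this plan leaves the exocyclic centre, the hardest one, uncontrolled. On mechanism, both are 5-exo closures resting on known reactivity and are equal there. On step economy, the saved deprotection step is expected to be consumed by the stereochemical repair.

**Alternative 2:** Two ring bonds are cut, O1–C2 and C3–C4, giving the racemic vinyl epoxide A3 and the arylidene malonate A4.
- Forward key step: zerovalent palladium (for example Pd2(dba)3 with a phosphine) would ionise A3 to a zwitterionic π-allylpalladium alkoxide. The alkoxide adds to the benzylidene carbon of A4, and the malonate anion attacks the internal allyl terminus to give A5.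
- In favour: it is the most convergent of the four plans, with the ring and two bonds from two fragments that are each one or two steps from commercial materials. The π-allyl intermediate equilibrates, so a chiral ligand could in principle convert racemic A3 into one enantiomer of A5. The 2,4-cis relationship is the one required. On convergence and on the number of steps to the ring it is the better plan.
- Against: only C2 and C4 are set. C3 emerges quaternary and must lose one ester through an enolate that is β to O1 and can open the ring by retro-oxa-Michael reaction. The 1-arylvinyl group has one carbon too many, so the carbinol needs oxidative excision of the methylene carbon (not with ozone, which attacks the electron-rich rings) and a diastereoselective carbonyl reduction next to the epimerisable C4. The selectivity of the annulation rests on a ligand whose performance with this pair cannot be assumed.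
- Comparison: on structure, A5 holds the whole skeleton but leaves two of four centres open, while the chosen plan enters its key step with three fixed. On mechanism, both form O1–C2 by adding an oxygen nucleophile to an electrophilic benzylidene carbon and are equal in that. On step economy, about five operations would follow A5, so the total could be lower than that of the chosen plan if the two late centres behave, and higher if they need correction.

**Alternative 3:** The cuts are O1–C2 and the bond from C3 to its exocyclic carbon; C2 and C3 are taken back to an alkyne.
- Forward key step: in the homopropargylic alcohol A6 (C4 and carbinol centres in place, only the C5 hydroxyl free), divalent palladium, PdCl2(MeCN)2, would activate the aryl alkyne. The C5 hydroxyl would add 5-endo-dig, CO would insert into the vinylpalladium bond and methanol would release the ester A7. p-Benzoquinone would return zerovalent palladium to the divalent state.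
- In favour: the key step makes no sp3 centre and has no stereochemical issue of its own. The electron-rich aryl group polarises the alkyne in the right sense. The C3 carbon arrives at the ester level. All-silyl protection would allow one final fluoride treatment and avoid hydrogenolysis near benzylic C–O bonds; here the alternative is the better plan.
- Against: C2 and C3 are left as a tetrasubstituted donor–acceptor alkene, a hard type to reduce. Hydrogen added from the face opposite the C4 substituent would give the all-cis ring, so C3 would then have to be epimerised through an ester enolate that is β to O1 and can eliminate with ring opening. Protodepalladation without carbonylation competes, and acid formed during turnover in methanol threatens the benzylic silyl ether.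
- Comparison: on structure, this plan postpones two ring centres to a reduction whose selectivity is thermodynamic at best; the chosen plan postpones one and forms it in the ring closure. On mechanism, both rely on the C5 hydroxyl attacking an activated C2 and both are known reaction types, so they are equal there. On step economy, it is of comparable length to the ring and one step shorter at the end, but probably two steps longer for reduction and epimerisation.

Key step: step 13

## Route

**Step 1**
Reactants: 1 3',4'-dihydroxyacetophenone
Product: 2 1-[3,4-bis(benzyloxy)phenyl]ethan-1-one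
Conditions: BnBr (2.3 eq), K2CO3 (3 eq), DMF, 60 °C
Reagents that add atoms: benzyl bromide, BrCc1ccccc1
Why: Williamson etherification of both phenols; carbonate is too weak to enolise the methyl ketone, so only O-alkylation should occur. The benzyl ethers keep the catechol inert to base, hydride, Ag2O and fluoride until the last step.

**Step 2**
Reactants: 2 1-[3,4-bis(benzyloxy)phenyl]ethan-1-one; 3 dimethyl carbonate
Product: 4 methyl 3-[3,4-bis(benzyloxy)phenyl]-3-oxopropanoate
Conditions: NaH (2.5 eq), (MeO)2CO (5 eq), THF, reflux; aq. HCl quench
Reagents that add atoms: none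
Why: Crossed Claisen condensation of the ketone enolate with the carbonate, driven to completion by irreversible deprotonation of the β-keto ester formed.

**Step 3**
Reactants: 4 methyl 3-[3,4-bis(benzyloxy)phenyl]-3-oxopropanoate; 5 methyl bromoacetate
Product: 6 dimethyl 2-[3,4-bis(benzyloxy)benzoyl]butanedioate (racemic)
Conditions: K2CO3 (1.5 eq), acetone, rt
Reagents that add atoms: none
Why: SN2 C-alkylation of the stabilised β-keto ester enolate; a weak base and one equivalent of bromide limit dialkylation. The new centre stays acidic and is left racemic on purpose for step 4.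

**Step 4**
Reactants: 6 dimethyl 2-[3,4-bis(benzyloxy)benzoyl]butanedioate
Product: 8 methyl (2R,3R)-2-[3,4-bis(benzyloxy)phenyl]-5-oxooxolane-3-carboxylate, via syn-hydroxy diester 7 (not isolated)
Conditions: RuCl[(R,R)-TsDPEN](p-cymene) (1 mol%), HCO2H/Et3N (5:2), DMF, 40 °C; then PPTS (cat.), PhMe, 60 °C
Reagents that add atoms: none
Why: Noyori–Ikariya asymmetric transfer hydrogenation with dynamic kinetic resolution: the carbon between ketone and ester racemises through the enol faster than the ketone is reduced, the catalyst delivers hydride to one face of the aryl ketone (carbinol R) and preferentially reduces the enantiomer leading to the syn hydroxy diester 7. 7 lactonises onto the γ-ester to the trans lactone 8, which is also the more stable diastereomer, so the C2 aryl group and the C3 ester should end up trans.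

**Step 5**
Reactants: 9 vanillin
Product: 10 4-formyl-2-methoxyphenyl 2,2-dimethylpropanoate
Conditions: PivCl (1.1 eq), Et3N (1.3 eq), DMAP (cat.), CH2Cl2, 0 °C → rt
Reagents that add atoms: pivaloyl chloride, CC(C)(C)C(=O)Cl
Why: O-acylation of the phenol. The hindered aryl ester tolerates borohydride, PBr3 and a lactone enolate, lowers the tendency of the later benzylic bromide to ionise, and is removed without a step of its own by the hydride of step 9.

**Step 6**
Reactants: 10 4-formyl-2-methoxyphenyl 2,2-dimethylpropanoate
Product: 11 4-(hydroxymethyl)-2-methoxyphenyl 2,2-dimethylpropanoate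
Conditions: NaBH4 (0.5 eq), THF/MeOH (10:1), 0 °C, 20 min
Reagents that add atoms: none
Why: Chemoselective borohydride reduction of the aldehyde; the hindered aryl pivalate should survive the short, cold exposure.

**Step 7**
Reactants: 11 4-(hydroxymethyl)-2-methoxyphenyl 2,2-dimethylpropanoate
Product: 12 4-(bromomethyl)-2-methoxyphenyl 2,2-dimethylpropanoate
Conditions: PBr3 (0.4 eq), CH2Cl2, 0 °C
Reagents that add atoms: phosphorus tribromide, BrP(Br)Br
Why: Conversion of the benzylic alcohol into the bromide through its phosphite ester (SN2 by bromide).

**Step 8**
Reactants: 8 methyl (2R,3R)-2-[3,4-bis(benzyloxy)phenyl]-5-oxooxolane-3-carboxylate; 12 4-(bromomethyl)-2-methoxyphenyl 2,2-dimethylpropanoate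
Product: 14 methyl (2R,3R,4R)-2-[3,4-bis(benzyloxy)phenyl]-4-{[3-methoxy-4-(pivaloyloxy)phenyl]methyl}-5-oxooxolane-3-carboxylate, via lithium lactone enolate 13 (not isolated)
Conditions: LiN(SiMe3)2 (1.05 eq), THF, −78 °C; then 12 (1.1 eq), −78 → −40 °C
Reagents that add atoms: none
Why: Lactone enolate alkylation: the lactone α-CH2 is more acidic and more accessible than the tertiary C–H next to the methyl ester, so one equivalent of amide base at −78 °C should give enolate 13, which is benzylated (SN2) on the face opposite the neighbouring C3 ester. This is the trans-selective alkylation of β-substituted γ-butyrolactone enolates used for dibenzylbutyrolactone lignans; it sets C4 of the lactone (C3 of the target) and gives the all-trans lactone.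

**Step 9**
Reactants: 14 methyl (2R,3R,4R)-2-[3,4-bis(benzyloxy)phenyl]-4-{[3-methoxy-4-(pivaloyloxy)phenyl]methyl}-5-oxooxolane-3-carboxylate
Product: 15 (2S,3R)-2-{(R)-[3,4-bis(benzyloxy)phenyl](hydroxy)methyl}-3-[(4-hydroxy-3-methoxyphenyl)methyl]butane-1,4-diol
Conditions: LiAlH4 (5 eq), THF, 0 °C → rt; aq. potassium sodium tartrate
Reagents that add atoms: none
Why: Exhaustive LiAlH4 reduction: the lactone opens to the carbinol and the C3 hydroxymethyl group, the ester becomes the C5 hydroxymethyl group and the aryl pivalate is cleaved to the free guaiacol. No stereocentre is created or epimerised and benzyl ethers are inert to hydride.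

**Step 10**
Reactants: 15 (2S,3R)-2-{(R)-[3,4-bis(benzyloxy)phenyl](hydroxy)methyl}-3-[(4-hydroxy-3-methoxyphenyl)methyl]butane-1,4-diol
Product: 16 (2S,3R)-2-{(R)-[3,4-bis(benzyloxy)phenyl](hydroxy)methyl}-3-{[3-methoxy-4-(pivaloyloxy)phenyl]methyl}butane-1,4-diyl bis(2,2-dimethylpropanoate)
Conditions: PivCl (3.3 eq), pyridine, CH2Cl2, −20 → 0 °C
Reagents that add atoms: pivaloyl chloride, CC(C)(C)C(=O)Cl
Why: Sterically controlled acylation: the bulky acid chloride should esterify the phenol and both primary hydroxyls far faster than the secondary benzylic hydroxyl, which is flanked by an aryl ring and a branched carbon.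

**Step 11**
Reactants: 16 (2S,3R)-2-{(R)-[3,4-bis(benzyloxy)phenyl](hydroxy)methyl}-3-{[3-methoxy-4-(pivaloyloxy)phenyl]methyl}butane-1,4-diyl bis(2,2-dimethylpropanoate)
Product: 17 (2S,3R)-2-{(R)-[3,4-bis(benzyloxy)phenyl][(tert-butyldimethylsilyl)oxy]methyl}-3-{[3-methoxy-4-(pivaloyloxy)phenyl]methyl}butane-1,4-diyl bis(2,2-dimethylpropanoate)
Conditions: TBSOTf (1.5 eq), 2,6-lutidine (3 eq), CH2Cl2, −78 → 0 °C
Reagents that add atoms: tert-butyldimethylsilyl trifluoromethanesulfonate, CC(C)(C)[Si](C)(C)OS(=O)(=O)C(F)(F)F
Why: Silylation of a hindered secondary alcohol with a silyl triflate; the lutidine buffer and low temperature keep the electron-rich benzylic C–O bond from ionising. The configuration at the carbinol carbon is untouched because only the O–H bond reacts.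

**Step 12**
Reactants: 17 (2S,3R)-2-{(R)-[3,4-bis(benzyloxy)phenyl][(tert-butyldimethylsilyl)oxy]methyl}-3-{[3-methoxy-4-(pivaloyloxy)phenyl]methyl}butane-1,4-diyl bis(2,2-dimethylpropanoate)
Product: 18 (2S,3R)-2-{(R)-[3,4-bis(benzyloxy)phenyl][(tert-butyldimethylsilyl)oxy]methyl}-3-[(4-hydroxy-3-methoxyphenyl)methyl]butane-1,4-diol
Conditions: iBu2AlH (7 eq), CH2Cl2, −78 °C; aq. potassium sodium tartrate
Reagents that add atoms: none
Why: Reductive de-acylation: the hydride reduces the aryl pivalate and both alkyl pivalates and frees the phenol and the two primary hydroxyls. The cold, non-basic aluminium alkoxide medium is preferred to alkoxide-mediated ester cleavage because it gives the silyl group no chance to migrate from the secondary to the neighbouring primary oxygen.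

**Step 13**
Reactants: 18 (2S,3R)-2-{(R)-[3,4-bis(benzyloxy)phenyl][(tert-butyldimethylsilyl)oxy]methyl}-3-[(4-hydroxy-3-methoxyphenyl)methyl]butane-1,4-diol
Product: 20 4-[(2S,3R,4S)-4-{(R)-[3,4-bis(benzyloxy)phenyl][(tert-butyldimethylsilyl)oxy]methyl}-3-(hydroxymethyl)oxolan-2-yl]-2-methoxyphenol, via p-quinone methide 19 (not isolated)
Conditions: Ag2O (2 eq), CH2Cl2 (0.01 M), rt, dark
Reagents that add atoms: none
Why: Ag2O removes two electrons and two protons from the only free phenol of 18 (phenoxyl radical, then loss of a benzylic hydrogen) to give p-quinone methide 19, whose exocyclic carbon is the future C2. The hydroxyl on the future C5 adds to that carbon in a 5-exo-trig oxa-Michael closure that forms O1–C2 and the oxolane ring, and the guaiacol rearomatises; the closest known reaction type is the oxidation of 4-alkyl-2-methoxyphenols to quinone methides with Ag2O or DDQ and capture by a tethered hydroxyl, the ring-forming event of tetrahydrofuran lignan biosynthesis. C2 is the only new stereocentre: closure through the envelope that keeps the C3 hydroxymethyl group and the bulky C4 side chain pseudo-equatorial places the quinonoid ring trans to the C3 substituent, and since addition to a quinone methide is reversible the more stable 2,3-trans-3,4-trans isomer should also prevail on equilibration. Chemoselectivity of oxidation is secured by the benzyl ethers on the catechol, which leave the guaiacol as the only oxidisable phenol. Regioselectivity of capture is secured by the silyl ether on the carbinol oxygen, which would otherwise close a 2,5-diaryl oxolane, and by ring size, since the other primary hydroxyl could only form an oxetane. The neutral, heterogeneous oxidant is chosen so that the dibenzyloxyphenyl ring does not add to 19 in a Friedel–Crafts sense (six-membered aryltetralin closure), and high dilution disfavours intermolecular capture and phenoxyl dimerisation.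

**Step 14**
Reactants: 20 4-[(2S,3R,4S)-4-{(R)-[3,4-bis(benzyloxy)phenyl][(tert-butyldimethylsilyl)oxy]methyl}-3-(hydroxymethyl)oxolan-2-yl]-2-methoxyphenol
Product: 21 4-[(2S,3R,4S)-4-{(R)-[3,4-bis(benzyloxy)phenyl](hydroxy)methyl}-3-(hydroxymethyl)oxolan-2-yl]-2-methoxyphenol
Conditions: Bu4NF (2 eq), AcOH (2 eq), THF, 0 °C → rt
Reagents that add atoms: none
Why: Fluoride-induced Si–O cleavage driven by the strength of the Si–F bond. Acetic acid buffering keeps the medium near neutral, which protects the para-hydroxybenzylic ether at C2 from base- or acid-induced opening; benzyl ethers are unaffected.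

**Step 15**
Reactants: 21 4-[(2S,3R,4S)-4-{(R)-[3,4-bis(benzyloxy)phenyl](hydroxy)methyl}-3-(hydroxymethyl)oxolan-2-yl]-2-methoxyphenol
Product: 22 4-{(R)-hydroxy[(3S,4R,5S)-5-(4-hydroxy-3-methoxyphenyl)-4-(hydroxymethyl)oxolan-3-yl]methyl}benzene-1,2-diol (the target; 2S,3R,4S in the ring numbering used here)
Conditions: H2 (1 atm), 10% Pd/C, EtOAc, rt; stopped after uptake of 2 eq
Reagents that add atoms: none
Why: Hydrogenolysis of the two aryl benzyl ethers; in neutral solvent at atmospheric pressure aryl O–CH2Ph bonds should cleave much faster than the benzylic carbinol C–OH and the O1–C2 bond, as in debenzylations of O-benzylated 1-aryl-alkanols and 2-aryl-oxolane lignans. Filtration and evaporation give the air-sensitive catechol without exposure to base.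

## Compound list

1 | 3',4'-dihydroxyacetophenone | CC(=O)c1ccc(O)c(O)c1 | starting material
2 | 1-[3,4-bis(benzyloxy)phenyl]ethan-1-one | CC(=O)c1ccc(OCc2ccccc2)c(OCc2ccccc2)c1 | intermediate
3 | dimethyl carbonate | COC(=O)OC | starting material
4 | methyl 3-[3,4-bis(benzyloxy)phenyl]-3-oxopropanoate | COC(=O)CC(=O)c1ccc(OCc2ccccc2)c(OCc2ccccc2)c1 | intermediate
5 | methyl bromoacetate | COC(=O)CBr | starting material
6 | dimethyl 2-[3,4-bis(benzyloxy)benzoyl]butanedioate, racemic | COC(=O)CC(C(=O)OC)C(=O)c1ccc(OCc2ccccc2)c(OCc2ccccc2)c1 | intermediate
7 | dimethyl (2R)-2-{(R)-[3,4-bis(benzyloxy)phenyl](hydroxy)methyl}butanedioate (syn) | COC(=O)C[C@@H](C(=O)OC)[C@@H](O)c1ccc(OCc2ccccc2)c(OCc2ccccc2)c1 | intermediate, not isolated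
8 | methyl (2R,3R)-2-[3,4-bis(benzyloxy)phenyl]-5-oxooxolane-3-carboxylate (trans) | O=C1C[C@@H](C(=O)OC)[C@H](c2ccc(OCc3ccccc3)c(OCc3ccccc3)c2)O1 | intermediate
9 | vanillin | COc1cc(C=O)ccc1O | starting material
10 | 4-formyl-2-methoxyphenyl 2,2-dimethylpropanoate | COc1cc(C=O)ccc1OC(=O)C(C)(C)C | intermediate
11 | 4-(hydroxymethyl)-2-methoxyphenyl 2,2-dimethylpropanoate | COc1cc(CO)ccc1OC(=O)C(C)(C)C | intermediate
12 | 4-(bromomethyl)-2-methoxyphenyl 2,2-dimethylpropanoate | COc1cc(CBr)ccc1OC(=O)C(C)(C)C | intermediate
13 | lithium enolate of 8 (lactone enolate) | [Li+].[O-]C1=C[C@@H](C(=O)OC)[C@H](c2ccc(OCc3ccccc3)c(OCc3ccccc3)c2)O1 | intermediate, not isolated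
14 | methyl (2R,3R,4R)-2-[3,4-bis(benzyloxy)phenyl]-4-{[3-methoxy-4-(pivaloyloxy)phenyl]methyl}-5-oxooxolane-3-carboxylate | COc1cc(C[C@H]2C(=O)O[C@@H](c3ccc(OCc4ccccc4)c(OCc4ccccc4)c3)[C@@H]2C(=O)OC)ccc1OC(=O)C(C)(C)C | intermediate
15 | (2S,3R)-2-{(R)-[3,4-bis(benzyloxy)phenyl](hydroxy)methyl}-3-[(4-hydroxy-3-methoxyphenyl)methyl]butane-1,4-diol | COc1cc(C[C@@H](CO)[C@@H](CO)[C@@H](O)c2ccc(OCc3ccccc3)c(OCc3ccccc3)c2)ccc1O | intermediate
16 | (2S,3R)-2-{(R)-[3,4-bis(benzyloxy)phenyl](hydroxy)methyl}-3-{[3-methoxy-4-(pivaloyloxy)phenyl]methyl}butane-1,4-diyl bis(2,2-dimethylpropanoate) | COc1cc(C[C@@H](COC(=O)C(C)(C)C)[C@@H](COC(=O)C(C)(C)C)[C@@H](O)c2ccc(OCc3ccccc3)c(OCc3ccccc3)c2)ccc1OC(=O)C(C)(C)C | intermediate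
17 | (2S,3R)-2-{(R)-[3,4-bis(benzyloxy)phenyl][(tert-butyldimethylsilyl)oxy]methyl}-3-{[3-methoxy-4-(pivaloyloxy)phenyl]methyl}butane-1,4-diyl bis(2,2-dimethylpropanoate) | COc1cc(C[C@@H](COC(=O)C(C)(C)C)[C@@H](COC(=O)C(C)(C)C)[C@@H](O[Si](C)(C)C(C)(C)C)c2ccc(OCc3ccccc3)c(OCc3ccccc3)c2)ccc1OC(=O)C(C)(C)C | intermediate
18 | (2S,3R)-2-{(R)-[3,4-bis(benzyloxy)phenyl][(tert-butyldimethylsilyl)oxy]methyl}-3-[(4-hydroxy-3-methoxyphenyl)methyl]butane-1,4-diol (precursor of the key step) | COc1cc(C[C@@H](CO)[C@@H](CO)[C@@H](O[Si](C)(C)C(C)(C)C)c2ccc(OCc3ccccc3)c(OCc3ccccc3)c2)ccc1O | intermediate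
19 | p-quinone methide of 18 (2-methoxy-4-alkylidenecyclohexa-2,5-dien-1-one, chain centres as in 18) | COC1=CC(=C[C@@H](CO)[C@@H](CO)[C@@H](O[Si](C)(C)C(C)(C)C)c2ccc(OCc3ccccc3)c(OCc3ccccc3)c2)C=CC1=O | intermediate, not isolated
20 | 4-[(2S,3R,4S)-4-{(R)-[3,4-bis(benzyloxy)phenyl][(tert-butyldimethylsilyl)oxy]methyl}-3-(hydroxymethyl)oxolan-2-yl]-2-methoxyphenol (product of the key step) | COc1cc([C@H]2OC[C@@H]([C@@H](O[Si](C)(C)C(C)(C)C)c3ccc(OCc4ccccc4)c(OCc4ccccc4)c3)[C@@H]2CO)ccc1O | intermediate
21 | 4-[(2S,3R,4S)-4-{(R)-[3,4-bis(benzyloxy)phenyl](hydroxy)methyl}-3-(hydroxymethyl)oxolan-2-yl]-2-methoxyphenol | COc1cc([C@H]2OC[C@@H]([C@@H](O)c3ccc(OCc4ccccc4)c(OCc4ccccc4)c3)[C@@H]2CO)ccc1O | intermediate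
22 | 4-{(R)-hydroxy[(3S,4R,5S)-5-(4-hydroxy-3-methoxyphenyl)-4-(hydroxymethyl)oxolan-3-yl]methyl}benzene-1,2-diol | COc1cc([C@H]2OC[C@@H]([C@@H](O)c3ccc(O)c(O)c3)[C@@H]2CO)ccc1O | target

## Step count and least certain steps

Total step count: 15. Longest linear sequence: 12 steps (steps 1–4 and 8–15, from 1); the bromide branch (steps 5–7, from 9) is three steps.

**Step 13 (key step).**
- What may go wrong: one-electron chemistry of the phenoxyl radical (C–C or C–O coupling at the free ortho position of the guaiacol) before the second oxidation, tautomerisation of 19 to the conjugated styrene, or Friedel–Crafts attack of the dibenzyloxyphenyl ring on 19. These compete because a guaiacol with only one ortho substituent gives a quinone methide that forms slowly and is short-lived.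
- Fallback (from 18, back at 20): oxidation and ring closure are separated. 18 would be oxidised with DDQ, a two-electron hydride-abstracting oxidant, in CH2Cl2/MeOH at 0 °C, so that 19 is intercepted at once by the solvent as the benzylic methyl ether of 18 F1 (both epimers at the new carbon; any 20 formed directly is welcome). F1 would then be treated with catalytic PPTS and 4 Å molecular sieves in CH2Cl2 at 40 °C. The para-hydroxybenzylic ether ionises far more readily than the silylated carbinol, methanol is lost, and the C5 hydroxyl should close the ring under thermodynamic control to 20.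

**Step 4.**
- What may go wrong: racemisation of the carbon between ketone and ester that does not keep pace with reduction, or weak syn/anti discrimination, giving a mixture of lactone diastereomers; the electron-rich aryl ketone is a slow substrate, which makes this more likely.
- Fallback (from 4, back at 8): the two centres are set in separate steps. 4, which has no labile stereocentre, would be reduced with the same catalyst and HCO2H/Et3N to the β-hydroxy ester F2. Fráter–Seebach alkylation of its dianion (LiN(iPr)2, 2.2 eq, THF, −78 → −20 °C) with 5 would give the anti hydroxy diester F3, which lactonises (PPTS, PhMe) to the cis lactone ester F4. Equilibration of C3, α to the ester, with catalytic DBU in toluene should then deliver the more stable trans lactone 8. The same DBU treatment would also correct any cis lactone formed in step 4 itself.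

**Step 8.**
- What may go wrong: competing deprotonation at C3 (α to the methyl ester) followed by β-elimination of the lactone carboxylate with ring opening, or attack of the enolate on the aryl pivalate.
- Fallback (from 8, back at 15): the ester is replaced by a carboxylate, whose α-C–H is not acidic. 8 would be saponified (LiOH, THF/H2O, 0 °C; then aq. HCl to pH 2, which recloses the γ-lactone) to the trans paraconic acid F5. Its dianion (LiN(SiMe3)2, 2.2 eq, THF, −78 °C) would be alkylated with 12 trans to the carboxylate to give the benzylated acid lactone F6. LiAlH4 (THF, 0 °C → reflux) would reduce acid, lactone and aryl pivalate of F6 directly to 15; an ester formed from the carboxylate and excess 12 would be reduced to the same product.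

**Step 15.**
- What may go wrong: over-reduction, that is hydrogenolysis of the benzylic carbinol C–OH bond or of the O1–C2 bond once the aryl benzyl ethers have gone, both being activated by para oxygen substituents.
- Fallback (from 20, back at 22): the order of the last two steps is reversed so that the carbinol oxygen still carries its bulky silyl group during hydrogenolysis. 20 would be hydrogenolysed (H2, 10% Pd/C, EtOAc) to the silyl ether of the target F7, which would then be desilylated with Bu4NF/AcOH in THF under argon to 22.

## Further compounds

F1 | step 13 | benzylic methyl ether of 18 (methoxy group on the guaiacyl-bearing carbon, both epimers there, other centres as in 18) | COc1cc(C(OC)[C@@H](CO)[C@@H](CO)[C@@H](O[Si](C)(C)C(C)(C)C)c2ccc(OCc3ccccc3)c(OCc3ccccc3)c2)ccc1O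
F2 | step 4 | methyl (3R)-3-[3,4-bis(benzyloxy)phenyl]-3-hydroxypropanoate | COC(=O)C[C@@H](O)c1ccc(OCc2ccccc2)c(OCc2ccccc2)c1
F3 | step 4 | dimethyl (2S)-2-{(R)-[3,4-bis(benzyloxy)phenyl](hydroxy)methyl}butanedioate (anti) | COC(=O)C[C@H](C(=O)OC)[C@@H](O)c1ccc(OCc2ccccc2)c(OCc2ccccc2)c1
F4 | step 4 | methyl (2R,3S)-2-[3,4-bis(benzyloxy)phenyl]-5-oxooxolane-3-carboxylate (cis) | O=C1C[C@H](C(=O)OC)[C@H](c2ccc(OCc3ccccc3)c(OCc3ccccc3)c2)O1
F5 | step 8 | (2R,3R)-2-[3,4-bis(benzyloxy)phenyl]-5-oxooxolane-3-carboxylic acid | O=C1C[C@@H](C(=O)O)[C@H](c2ccc(OCc3ccccc3)c(OCc3ccccc3)c2)O1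
F6 | step 8 | (2R,3R,4R)-2-[3,4-bis(benzyloxy)phenyl]-4-{[3-methoxy-4-(pivaloyloxy)phenyl]methyl}-5-oxooxolane-3-carboxylic acid | COc1cc(C[C@H]2C(=O)O[C@@H](c3ccc(OCc4ccccc4)c(OCc4ccccc4)c3)[C@@H]2C(=O)O)ccc1OC(=O)C(C)(C)C
F7 | step 15 | 4-[(R)-[(tert-butyldimethylsilyl)oxy]{(3S,4R,5S)-5-(4-hydroxy-3-methoxyphenyl)-4-(hydroxymethyl)oxolan-3-yl}methyl]benzene-1,2-diol | COc1cc([C@H]2OC[C@@H]([C@@H](O[Si](C)(C)C(C)(C)C)c3ccc(O)c(O)c3)[C@@H]2CO)ccc1O
A1 | alternative 1 | N-acyloxyphthalimide of the O-carboxymethyl ether of (E)-1-[4-(benzyloxy)-3-methoxyphenyl]-2-[(benzyloxy)methyl]-4-[3,4-bis(benzyloxy)phenyl]but-3-en-1-ol, C2 and C3 configured as in the target | COc1cc([C@@H](OCC(=O)ON2C(=O)c3ccccc3C2=O)[C@@H](COCc2ccccc2)/C=C/c2ccc(OCc3ccccc3)c(OCc3ccccc3)c2)ccc1OCc1ccccc1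
A2 | alternative 1 | tetra-O-benzyl derivative of the target skeleton, both epimers at the carbinol carbon | COc1cc([C@H]2OC[C@@H](C(O)c3ccc(OCc4ccccc4)c(OCc4ccccc4)c3)[C@@H]2COCc2ccccc2)ccc1OCc1ccccc1
A3 | alternative 2 | rac-2-{1-[3,4-bis(benzyloxy)phenyl]ethenyl}oxirane | C=C(C1CO1)c1ccc(OCc2ccccc2)c(OCc2ccccc2)c1
A4 | alternative 2 | dimethyl 2-{[4-(benzyloxy)-3-methoxyphenyl]methylidene}propanedioate | COC(=O)C(=Cc1ccc(OCc2ccccc2)c(OC)c1)C(=O)OC
A5 | alternative 2 | dimethyl 2,4-cis-2-[4-(benzyloxy)-3-methoxyphenyl]-4-{1-[3,4-bis(benzyloxy)phenyl]ethenyl}oxolane-3,3-dicarboxylate | COc1cc([C@H]2OC[C@@H](C(=C)c3ccc(OCc4ccccc4)c(OCc4ccccc4)c3)C2(C(=O)OC)C(=O)OC)ccc1OCc1ccccc1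
A6 | alternative 3 | 2-{[3,4-bis(tert-butyldimethylsilyloxy)phenyl](tert-butyldimethylsilyloxy)methyl}-4-[4-(tert-butyldimethylsilyloxy)-3-methoxyphenyl]but-3-yn-1-ol, configured as C4 and the carbinol carbon of the target | COc1cc(C#C[C@H]([C@@H](O[Si](C)(C)C(C)(C)C)c2ccc(O[Si](C)(C)C(C)(C)C)c(O[Si](C)(C)C(C)(C)C)c2)CO)ccc1O[Si](C)(C)C(C)(C)C
A7 | alternative 3 | methyl 2-[4-(tert-butyldimethylsilyloxy)-3-methoxyphenyl]-4-{[3,4-bis(tert-butyldimethylsilyloxy)phenyl](tert-butyldimethylsilyloxy)methyl}-4,5-dihydrofuran-3-carboxylate | COc1cc(C2=C(C(=O)OC)[C@H]([C@@H](O[Si](C)(C)C(C)(C)C)c3ccc(O[Si](C)(C)C(C)(C)C)c(O[Si](C)(C)C(C)(C)C)c3)CO2)ccc1O[Si](C)(C)C(C)(C)C
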